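**Retrosynthetic overview**
1. Target ⇒ C8‑OH/C9‑OPMB macrocycle + (2R,3R)‑epoxyangelic acid (Yamaguchi ester, then DDQ); the acid comes from methyl angelate by Sharpless epoxidation.
2. Ten‑membered carbocycle (last ring) ⇒ ring‑closing metathesis at C1=C10 of a cis‑fused α‑methylene‑γ‑butyrolactone that carries both arms.
3. Lactone (second ring) ⇒ isoxazoline (N–O cleavage, ketone methylenation, oxidative lactonisation); west arm from a C5 aldehyde (Still–Gennari, Keck allylation), east arm from a C10 methyl ketone (Wittig).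
4. Aldehyde + ketone ⇒ ozonolysis of a cyclohexene template; isoxazoline (first ring) ⇒ nitrile oxide cycloaddition to a protected cyclohexadienediol.
5. Dienediol ⇒ toluene by dioxygenase‑catalysed cis‑dihydroxylation (sets C8 and C9).

Assumption: positions are called C1–C15 in germacranolide fashion (lactone O on C6, C7–C11(=C13H2)–C12(=O), ester on C8, OH on C9, C10(C14H3)=C1, C2H2, OAc on C3, C4(C15H3)=C5); in these terms the target is 3S,6R,7R,8S,9R with a (2R,3R)‑2,3‑epoxy‑2‑methylbutanoate and both ring alkenes Z.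

**Route**

Step 1
Reactants: 1 toluene
Product: 2 (1S,2R)-3-methylcyclohexa-3,5-diene-1,2-diol
Conditions: toluene dioxygenase in whole cells of E. coli JM109(pDTG601A), toluene fed as vapour, air, glycerol as hydride source, phosphate buffer pH 7.2, 30 °C
Reagents that add atoms: dioxygen, O=O
Why: Toluene dioxygenase, an arene dioxygenase, adds both atoms of O2 to one face of the 2,3-bond of toluene (enzymatic arene cis-dihydroxylation), giving only the (1S,2R)-cis-diol and so setting C9 and C8 with the absolute configuration of the target.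

Step 2
Reactants: 2 cis-diol
Product: 3 p-methoxybenzylidene acetal of 2
Conditions: 4-MeOC6H4CH(OMe)2, PPTS (5 mol %), CH2Cl2, 0 °C
Reagents that add atoms: 4-methoxybenzaldehyde dimethyl acetal, COc1ccc(cc1)C(OC)OC
Why: Acid-catalysed transacetalisation of the cis-1,2-diol gives the five-membered acetal without touching a ring stereocentre, the weak acid and low temperature avoiding dehydration to cresol.

Step 3
Reactants: 3 acetal
Product: 4 C9-OPMB C8-OH dienol
Conditions: i-Bu2AlH (3 equiv), CH2Cl2, −78 → 0 °C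
Reagents that add atoms: none
Why: Regioselective reductive acetal opening, in which i-Bu2AlH coordinates the less hindered acetal oxygen (on C8, remote from the ring methyl), that C–O bond breaks and hydride is delivered to the oxocarbenium ion, leaving the PMB ether on O9 and a free C8 hydroxyl.

Step 4
Reactants: 4 dienol
Product: 5 C9-OPMB C8-OTBS diene
Conditions: TBSOTf, 2,6-lutidine, CH2Cl2, −78 °C
Reagents that add atoms: tert-butyldimethylsilyl triflate, CC(C)(C)[Si](C)(C)OS(=O)(=O)C(F)(F)F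
Why: Silylation of the remaining secondary hydroxyl with the silyl triflate and a hindered base runs cold and acid-free, so the dienyl ether does not aromatise and no stereocentre is touched.

Step 5
Reactants: 6 2-nitroethanol
Product: 7 tert-butyldimethyl(2-nitroethoxy)silane
Conditions: TBSCl, imidazole, DMF, 0 °C → rt
Reagents that add atoms: tert-butyldimethylsilyl chloride, CC(C)(C)[Si](C)(C)Cl
Why: Imidazole-promoted O-silylation of the primary alcohol gives the protected primary nitroalkane that serves as nitrile oxide precursor.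

Step 6
Reactants: 5 diene; 7 silyl nitro ether
Product: 9 (3aR,4S,5R,7aR)-isoxazoline (cis-fused 3a,4,5,7a-tetrahydro-1,2-benzoxazole), via silyloxyacetonitrile oxide 8 (not isolated)
Conditions: PhNCO (2.5 equiv), Et3N (10 mol %), toluene, 7 added over 12 h, 40 °C
Reagents that add atoms: none
Why: Mukaiyama dehydration of the nitroalkane gives the nitrile oxide, which undergoes Huisgen 1,3-dipolar cycloaddition at the less substituted C6=C7 bond with carbon bonding to the diene terminus C7 and oxygen to C6 (5-vinylisoxazoline regiochemistry) on the face opposite the C8/C9 ether groups, which sets C6 and C7 cis to each other and anti to O8/O9.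

Step 7
Reactants: 9 isoxazoline
Product: 11 isoxazoline keto aldehyde (C5 aldehyde, C10 methyl ketone), via ozonide 10 (not isolated)
Conditions: O3, CH2Cl2, −78 °C, Sudan red 7B end point; then PPh3, −78 °C → rt
Reagents that add atoms: ozone, [O-][O+]=O
Why: Ozonolysis with reductive work-up cleaves the only electron-rich C=C bond (C5=C10) into the C5 aldehyde and the C10 methyl ketone without touching the four stereocentres, the titrated end point sparing the PMB ring and the C=N bond.

Step 8
Reactants: 12 methyl bis(2,2,2-trifluoroethyl)phosphonoacetate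
Product: 13 methyl 2-[bis(2,2,2-trifluoroethoxy)phosphoryl]propanoate (racemic)
Conditions: NaH, THF, 0 °C; MeI, 0 °C → rt
Reagents that add atoms: iodomethane, CI
Why: C-Alkylation of the sodium enolate of the phosphonoacetate with iodomethane gives the α-methyl Still–Gennari reagent, whose stereocentre disappears in the next step.

Step 9
Reactants: 11 keto aldehyde; 13 α-methyl phosphonate
Product: 14 methyl (Z)-enoate ketone
Conditions: 13, KN(SiMe3)2, 18-crown-6, THF, −78 °C; then 11, −78 °C
Reagents that add atoms: none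
Why: Still–Gennari olefination, in which the trifluoroethyl phosphonate anion adds to the aldehyde much faster than to the ketone and the fast irreversible elimination gives the (Z)-trisubstituted enoate, fixing the C4=C5 geometry.

Step 10
Reactants: 14 enoate ketone
Product: 15 (Z)-enoate with isopropenyl group at C9
Conditions: Ph3PCH3Br, KOt-Bu, THF, 0 °C
Reagents that add atoms: methyltriphenylphosphonium bromide, C[P+](c1ccccc1)(c1ccccc1)c1ccccc1.[Br-]
Why: Wittig methylenation of the methyl ketone with the non-stabilised ylide is fast at 0 °C, so the α-alkoxy stereocentre C9 is not epimerised and the hindered enoate is left alone.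

Step 11
Reactants: 15 enoate
Product: 16 (Z)-allylic alcohol (C3H2OH)
Conditions: i-Bu2AlH (2.5 equiv), CH2Cl2, −78 °C
Reagents that add atoms: none
Why: 1,2-Reduction of the enoate by i-Bu2AlH at −78 °C gives the allylic alcohol with the Z geometry intact, the isoxazoline C=N bond being inert at this temperature.

Step 12
Reactants: 16 allylic alcohol
Product: 17 (Z)-enal
Conditions: Dess–Martin periodinane, pyridine, CH2Cl2, 0 °C; used at once
Reagents that add atoms: none
Why: Dess–Martin oxidation under pyridine buffering gives the α-methyl (Z)-enal without acid or base that could isomerise it to the E isomer.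

Step 13
Reactants: 17 enal
Product: 18 (3S)-homoallylic alcohol
Conditions: (S)-BINOL (20 mol %), Ti(Oi-Pr)4 (10 mol %), 4 Å MS, CH2Cl2; allylSnBu3, −20 °C, 48 h
Reagents that add atoms: allyltributylstannane, C=CC[Sn](CCCC)(CCCC)CCCC
Why: Keck asymmetric allylation, in which the (S)-BINOL–titanium Lewis acid directs allyl transfer from tin to the Si face of the aldehyde under catalyst control (the nearest stereocentre lies three bonds away), which sets C3 as S.

Step 14
Reactants: 18 alcohol
Product: 19 (3S)-acetate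
Conditions: Ac2O, pyridine, DMAP (cat.), CH2Cl2, 0 °C → rt
Reagents that add atoms: acetic anhydride, CC(=O)OC(C)=O
Why: DMAP-catalysed acylation puts the C3 acetate of the target on the only free hydroxyl.

Step 15
Reactants: 19 isoxazoline acetate
Product: 21 β-hydroxy ketone (C6-OH, C11=O), via hydroxy imine 20 (not isolated)
Conditions: Mo(CO)6, MeCN/H2O 15:1, 80 °C
Reagents that add atoms: water, O
Why: Reductive N–O cleavage of the isoxazoline by zerovalent molybdenum followed by hydrolysis of the β-hydroxy imine unmasks the C6 hydroxyl and the C11 ketone under neutral conditions that leave the alkenes, the acetate and C7 untouched.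

Step 16
Reactants: 21 hydroxy ketone
Product: 22 C11=C13 methylene compound
Conditions: Zn, CH2Br2, TiCl4, THF (reagent aged at 5 °C); then 21, CH2Cl2, 0 °C → rt
Reagents that add atoms: dibromomethane, BrCBr
Why: Takai–Lombardo methylenation with the non-basic zinc/titanium gem-dimetallic reagent converts the ketone into the exocyclic methylene without enolisation (no epimerisation at C7, no β-elimination) and without attacking the acetate.

Step 17
Reactants: 22 bis-silyl ether
Product: 23 C6,C12-diol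
Conditions: HF·pyridine, pyridine, THF, 0 °C
Reagents that add atoms: none
Why: Selective desilylation, as buffered HF·pyridine cleaves the unhindered primary allylic silyl ether far faster than the flanked secondary C8 silyl ether and leaves acetate and PMB ether alone.

Step 18
Reactants: 23 diol
Product: 26 cis-fused α-methylene-γ-butyrolactone seco-diene, via hydroxy enal 24 (not isolated), via lactol 25 (not isolated)
Conditions: TEMPO (20 mol %), PhI(OAc)2 (2.5 equiv), CH2Cl2, rt
Reagents that add atoms: none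
Why: TEMPO/PhI(OAc)2 oxidative lactonisation, in which the primary allylic alcohol is oxidised selectively to the enal, this closes onto the C6 hydroxyl to a five-membered lactol and the lactol is oxidised on to the lactone, which is cis-fused because C6 and C7 are already fixed.

Step 19
Reactants: 26 seco-diene
Product: 27 (3S,6R,7R,8S,9R)-3-acetoxy-8-(TBS-oxy)-9-(PMB-oxy)germacra-1(10)Z,4Z,11(13)-trien-12,6-olide
Conditions: second-generation Grubbs catalyst (H2IMes)(PCy3)Cl2Ru=CHPh (15 mol %, two portions), toluene, 1 mM, 80 °C, argon sparge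
Reagents that add atoms: none
Why: Ring-closing metathesis, in which the ruthenium carbene loads on the monosubstituted C1 vinyl group and closes onto the isopropenyl group while the cis-fused lactone and the Z-C4=C5 bond hold the two arms together, the ten-membered ring accepting only the Z-C1=C10 alkene.

Step 20
Reactants: 27 macrocycle
Product: 28 C8 alcohol
Conditions: HF·pyridine, THF, 0 °C → rt
Reagents that add atoms: none
Why: Fluoride-mediated desilylation frees the C8 hydroxyl under conditions that do not touch the acetate, the PMB ether or the lactone.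

Step 21
Reactants: 29 methyl angelate
Product: 30 (Z)-2-methylbut-2-en-1-ol
Conditions: i-Bu2AlH (2.2 equiv), Et2O, −78 → 0 °C
Reagents that add atoms: none
Why: i-Bu2AlH reduces the ester to the allylic alcohol at low temperature without conjugate reduction or Z-to-E isomerisation.

Step 22
Reactants: 30 allylic alcohol
Product: 31 [(2S,3R)-2,3-dimethyloxiran-2-yl]methanol
Conditions: Ti(Oi-Pr)4 (10 mol %), L-(+)-diethyl tartrate (12 mol %), t-BuOOH, 4 Å MS, CH2Cl2, −20 °C
Reagents that add atoms: tert-butyl hydroperoxide, CC(C)(C)OO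
Why: Sharpless asymmetric epoxidation, in which the titanium tartrate catalyst with L-(+)-tartrate delivers oxygen to the alkene face that gives the (2S,3R)-epoxy alcohol, the cis relationship of the C3 methyl and the CH2OH coming from the Z alkene.

Step 23
Reactants: 31 epoxy alcohol
Product: 32 (2R,3R)-2,3-dimethyloxirane-2-carboxylic acid
Conditions: RuCl3·xH2O (2 mol %), NaIO4, CCl4/MeCN/H2O, rt
Reagents that add atoms: sodium periodate, [Na+].[O-]I(=O)(=O)=O
Why: Ruthenium tetroxide made catalytically from RuCl3 and periodate oxidises the primary alcohol to the acid without opening the epoxide, the descriptor at C2 changing from S to R only because the substituent priorities change.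

Step 24
Reactants: 28 C8 alcohol; 32 epoxy acid
Product: 34 C8 epoxyangelate C9 PMB ether, via mixed anhydride 33 (not isolated)
Conditions: 32, 2,4,6-Cl3C6H2COCl, Et3N, THF, rt; then 28, DMAP, toluene, rt → 40 °C
Reagents that add atoms: none
Why: Yamaguchi esterification, in which DMAP attacks the mixed anhydride at the less hindered epoxy acyl carbon and the acylpyridinium acylates the hindered C8 hydroxyl without opening the epoxide, both partners keeping their configuration.

Step 25
Reactants: 34 PMB ether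
Product: 35 target CNP0299903.1
Conditions: DDQ, CH2Cl2/pH 7 phosphate buffer 10:1, 0 °C
Reagents that add atoms: none
Why: Oxidative PMB cleavage, in which DDQ abstracts hydride from the electron-rich benzylic position and water hydrolyses the oxocarbenium ion under neutral conditions, so neither acyl migration from O8 to O9 nor epoxide opening occurs.

**Compound list**

1 | toluene | Cc1ccccc1 | starting material
2 | (1S,2R)-3-methylcyclohexa-3,5-diene-1,2-diol | CC1=CC=C[C@H](O)[C@@H]1O | intermediate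
3 | (3aR,7aS)-2-(4-methoxyphenyl)-4-methyl-3a,7a-dihydro-1,3-benzodioxole (both epimers at the acetal carbon) | CC1=CC=C[C@@H]2OC(c3ccc(OC)cc3)O[C@H]12 | intermediate
4 | (1S,6R)-6-[(4-methoxybenzyl)oxy]-5-methylcyclohexa-2,4-dien-1-ol | CC1=CC=C[C@H](O)[C@@H]1OCc2ccc(OC)cc2 | intermediate
5 | tert-butyl{[(1S,6R)-6-[(4-methoxybenzyl)oxy]-5-methylcyclohexa-2,4-dien-1-yl]oxy}dimethylsilane | CC1=CC=C[C@H](O[Si](C)(C)C(C)(C)C)[C@@H]1OCc2ccc(OC)cc2 | intermediate
6 | 2-nitroethanol | OCC[N+](=O)[O-] | starting material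
7 | tert-butyldimethyl(2-nitroethoxy)silane | CC(C)(C)[Si](C)(C)OCC[N+](=O)[O-] | intermediate
8 | 2-[(tert-butyldimethylsilyl)oxy]acetonitrile oxide | CC(C)(C)[Si](C)(C)OCC#[N+][O-] | intermediate (not isolated)
9 | (3aR,4S,5R,7aR)-4-[(tert-butyldimethylsilyl)oxy]-3-{[(tert-butyldimethylsilyl)oxy]methyl}-5-[(4-methoxybenzyl)oxy]-6-methyl-3a,4,5,7a-tetrahydro-1,2-benzoxazole (ring O on C6, C11 on C7, both anti to O8/O9) | CC1=C[C@H]2ON=C(CO[Si](C)(C)C(C)(C)C)[C@H]2[C@H](O[Si](C)(C)C(C)(C)C)[C@@H]1OCc3ccc(OC)cc3 | intermediate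
10 | secondary ozonide of 9 (1,2,4-trioxolane bridging C5 and C10, both faces) | CC12OOC(O1)[C@H]3ON=C(CO[Si](C)(C)C(C)(C)C)[C@H]3[C@H](O[Si](C)(C)C(C)(C)C)[C@@H]2OCc4ccc(OC)cc4 | intermediate (not isolated)
11 | 3-(TBS-oxymethyl)-4,5-dihydro-1,2-oxazole-5-carbaldehyde carrying at ring C4 (= C7) the chain C8H(OTBS)–C9H(OPMB)–C10(=O)CH3; C6–C9 as in 9 | O=C[C@H]1ON=C(CO[Si](C)(C)C(C)(C)C)[C@H]1[C@H](O[Si](C)(C)C(C)(C)C)[C@H](OCc2ccc(OC)cc2)C(C)=O | intermediate
12 | methyl bis(2,2,2-trifluoroethyl)phosphonoacetate | COC(=O)CP(=O)(OCC(F)(F)F)OCC(F)(F)F | starting material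
13 | methyl 2-[bis(2,2,2-trifluoroethoxy)phosphoryl]propanoate (racemic) | COC(=O)C(C)P(=O)(OCC(F)(F)F)OCC(F)(F)F | intermediate
14 | 11 with C5H=O replaced by (Z)-C5H=C4(CH3)–CO2CH3; C10 ketone kept | COC(=O)/C(C)=C\[C@H]1ON=C(CO[Si](C)(C)C(C)(C)C)[C@H]1[C@H](O[Si](C)(C)C(C)(C)C)[C@H](OCc2ccc(OC)cc2)C(C)=O | intermediate
15 | 14 with C10(=O)CH3 replaced by isopropenyl C10(CH3)=CH2 | COC(=O)/C(C)=C\[C@H]1ON=C(CO[Si](C)(C)C(C)(C)C)[C@H]1[C@H](O[Si](C)(C)C(C)(C)C)[C@H](OCc2ccc(OC)cc2)C(C)=C | intermediate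
16 | (Z)-allylic alcohol: 15 with CO2CH3 reduced to C3H2OH | OC/C(C)=C\[C@H]1ON=C(CO[Si](C)(C)C(C)(C)C)[C@H]1[C@H](O[Si](C)(C)C(C)(C)C)[C@H](OCc2ccc(OC)cc2)C(C)=C | intermediate
17 | (Z)-enal: 16 with C3H=O | O=C/C(C)=C\[C@H]1ON=C(CO[Si](C)(C)C(C)(C)C)[C@H]1[C@H](O[Si](C)(C)C(C)(C)C)[C@H](OCc2ccc(OC)cc2)C(C)=C | intermediate
18 | (3S)-homoallylic alcohol: 17 with C3H(OH)–C2H2–C1H=CH2 | C=CC[C@H](O)/C(C)=C\[C@H]1ON=C(CO[Si](C)(C)C(C)(C)C)[C@H]1[C@H](O[Si](C)(C)C(C)(C)C)[C@H](OCc2ccc(OC)cc2)C(C)=C | intermediate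
19 | (3S)-acetate of 18 | C=CC[C@H](OC(C)=O)/C(C)=C\[C@H]1ON=C(CO[Si](C)(C)C(C)(C)C)[C@H]1[C@H](O[Si](C)(C)C(C)(C)C)[C@H](OCc2ccc(OC)cc2)C(C)=C | intermediate
20 | β-hydroxy imine: isoxazoline of 19 opened to C6-OH and C11(=NH)CH2OTBS | C=CC[C@H](OC(C)=O)/C(C)=C\[C@@H](O)[C@@H](C(=N)CO[Si](C)(C)C(C)(C)C)[C@H](O[Si](C)(C)C(C)(C)C)[C@H](OCc1ccc(OC)cc1)C(C)=C | intermediate (not isolated)
21 | β-hydroxy ketone: C6-OH, C11(=O)CH2OTBS; C3, C6–C9 unchanged | C=CC[C@H](OC(C)=O)/C(C)=C\[C@@H](O)[C@@H](C(=O)CO[Si](C)(C)C(C)(C)C)[C@H](O[Si](C)(C)C(C)(C)C)[C@H](OCc1ccc(OC)cc1)C(C)=C | intermediate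
22 | 21 with C11=O replaced by C11=C13H2 | C=CC[C@H](OC(C)=O)/C(C)=C\[C@@H](O)[C@@H](C(=C)CO[Si](C)(C)C(C)(C)C)[C@H](O[Si](C)(C)C(C)(C)C)[C@H](OCc1ccc(OC)cc1)C(C)=C | intermediate
23 | C6,C12-diol: 22 with free C12H2OH | C=CC[C@H](OC(C)=O)/C(C)=C\[C@@H](O)[C@@H](C(=C)CO)[C@H](O[Si](C)(C)C(C)(C)C)[C@H](OCc1ccc(OC)cc1)C(C)=C | intermediate
24 | hydroxy enal: 23 with C12H=O | C=CC[C@H](OC(C)=O)/C(C)=C\[C@@H](O)[C@@H](C(=C)C=O)[C@H](O[Si](C)(C)C(C)(C)C)[C@H](OCc1ccc(OC)cc1)C(C)=C | intermediate (not isolated)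
25 | lactol of 24 (3-methylene-tetrahydrofuran-2-ol, both anomers) | C=CC[C@H](OC(C)=O)/C(C)=C\[C@H]1OC(O)C(=C)[C@H]1[C@H](O[Si](C)(C)C(C)(C)C)[C@H](OCc2ccc(OC)cc2)C(C)=C | intermediate (not isolated)
26 | cis-β,γ-disubstituted α-methylene-γ-butyrolactone: γ-carbon C6 bears (Z)-C5H=C4(CH3)–(3S)-C3H(OAc)–C2H2–C1H=CH2, β-carbon C7 bears C8H(OTBS)–C9H(OPMB)–C10(CH3)=CH2 | C=CC[C@H](OC(C)=O)/C(C)=C\[C@H]1OC(=O)C(=C)[C@H]1[C@H](O[Si](C)(C)C(C)(C)C)[C@H](OCc2ccc(OC)cc2)C(C)=C | intermediate
27 | (3S,6R,7R,8S,9R)-3-acetoxy-8-[(tert-butyldimethylsilyl)oxy]-9-[(4-methoxybenzyl)oxy]germacra-1(10)Z,4Z,11(13)-trien-12,6-olide | C=C1C(=O)O[C@@H]2/C=C(/C)[C@@H](OC(C)=O)C/C=C(/C)[C@@H](OCc3ccc(OC)cc3)[C@@H](O[Si](C)(C)C(C)(C)C)[C@H]12 | intermediate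
28 | (3S,6R,7S,8S,9R)-3-acetoxy-8-hydroxy-9-[(4-methoxybenzyl)oxy]germacra-1(10)Z,4Z,11(13)-trien-12,6-olide (geometry unchanged; the C7 descriptor changes by priority only) | C=C1C(=O)O[C@@H]2/C=C(/C)[C@@H](OC(C)=O)C/C=C(/C)[C@@H](OCc3ccc(OC)cc3)[C@@H](O)[C@H]12 | intermediate
29 | methyl angelate (methyl (Z)-2-methylbut-2-enoate) | C/C=C(/C)C(=O)OC | starting material
30 | (Z)-2-methylbut-2-en-1-ol | C/C=C(/C)CO | intermediate
31 | [(2S,3R)-2,3-dimethyloxiran-2-yl]methanol | OC[C@]1(C)O[C@@H]1C | intermediate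
32 | (2R,3R)-2,3-dimethyloxirane-2-carboxylic acid | O=C(O)[C@]1(C)O[C@@H]1C | intermediate
33 | (2R,3R)-2,3-dimethyloxirane-2-carboxylic 2,4,6-trichlorobenzoic anhydride | O=C(OC(=O)[C@]1(C)O[C@@H]1C)c1c(Cl)cc(Cl)cc1Cl | intermediate (not isolated)
34 | (3S,6R,7R,8S,9R)-3-acetoxy-8-{[(2R,3R)-2,3-dimethyloxirane-2-carbonyl]oxy}-9-[(4-methoxybenzyl)oxy]germacra-1(10)Z,4Z,11(13)-trien-12,6-olide | C=C1C(=O)O[C@@H]2/C=C(/C)[C@@H](OC(C)=O)C/C=C(/C)[C@@H](OCc3ccc(OC)cc3)[C@@H](OC(=O)[C@]4(C)O[C@@H]4C)[C@H]12 | intermediate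
35 | (3S,6R,7R,8S,9R)-3-acetoxy-9-hydroxy-8-{[(2R,3R)-2,3-dimethyloxirane-2-carbonyl]oxy}germacra-1(10)Z,4Z,11(13)-trien-12,6-olide (CNP0299903.1) | C=C1C(=O)O[C@@H]2/C=C(/C)[C@@H](OC(C)=O)C/C=C(/C)[C@@H](O)[C@@H](OC(=O)[C@]3(C)O[C@@H]3C)[C@H]12 | target

**Step count and risk**

Total steps: 25. Longest linear sequence: 20 steps (toluene → target: steps 1–4, 6, 7, 9–20, 24, 25).

Most likely to fail, with fallbacks:

Step 3 (regiochemistry of the reductive acetal opening). If the PMB group ends on O8 or a mixture forms, the two hydroxyls are differentiated by sterics instead. The fallback sets out from 2: TBSCl and imidazole in DMF at −20 °C silylate the less hindered C8 hydroxyl to give (1R,6S)-6-[(tert-butyldimethylsilyl)oxy]-2-methylcyclohexa-2,4-dien-1-ol F1. The C9 hydroxyl is then etherified with 4-methoxybenzyl 2,2,2-trichloroacetimidate and catalytic La(OTf)3 in toluene, which is almost neutral and causes no silyl migration. This comes back to the route at 5.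

Step 6 (nitrile oxide cycloaddition: furoxan dimerisation may outrun addition to the hindered diene, or regiocontrol may be incomplete). The dipole is changed to a silyl nitronate, which cannot dimerise and tolerates heating. The fallback sets out from 7: Me3SiCl and Et3N give the trimethylsilyl nitronate F2. Heating F2 with diene 5 in toluene at 60–80 °C gives the N-(trimethylsilyloxy)isoxazolidine cycloadduct F3. Catalytic TsOH then eliminates trimethylsilanol, which comes back to the route at 9.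

Step 19 (metathesis to a trisubstituted alkene in a strained ten-membered ring: dimerisation, or no turnover at the hindered isopropenyl group). The ring is closed instead by an intramolecular Nozaki–Hiyama–Kishi coupling at C3–C4. The fallback sets out from 11:
- Stork–Zhao olefination of the aldehyde (Ph3P=C(I)CH3 from ethyltriphenylphosphonium iodide, n-BuLi, I2, NaN(SiMe3)2, −78 °C) gives the (Z)-vinyl iodide ketone F4.
- A Wittig reaction of its α-alkoxy methyl ketone with the ylide from [3-(tert-butyldimethylsilyloxy)propyl]triphenylphosphonium bromide and NaN(SiMe3)2 gives the (Z)-trisubstituted C10=C1 silyl ether F5.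
- Mo(CO)6 in wet MeCN gives the hydroxy ketone F6, and Takai–Lombardo methylenation gives the methylene compound F7.
- HF·pyridine removes both primary silyl groups to give the triol F8.
- TEMPO/PhI(OAc)2 converts one primary alcohol into the lactone and the other into the β,γ-unsaturated aldehyde, giving the iodo aldehyde lactone F9.
- CrCl2 with catalytic NiCl2 in DMSO at high dilution closes the ring to the macrocyclic C3 alcohol F10. The C3 epimers are separated and the unwanted one is inverted by a Mitsunobu reaction.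
- Acetylation (Ac2O, pyridine, DMAP) comes back to the route at 27.

**Further compounds**

F1 | step 3 | (1R,6S)-6-[(tert-butyldimethylsilyl)oxy]-2-methylcyclohexa-2,4-dien-1-ol | CC1=CC=C[C@H](O[Si](C)(C)C(C)(C)C)[C@@H]1O
F2 | step 6 | trimethylsilyl nitronate of 7 | CC(C)(C)[Si](C)(C)OCC=[N+]([O-])O[Si](C)(C)C
F3 | step 6 | N-(trimethylsilyloxy)isoxazolidine cycloadduct (ring as in 9, C11 sp3, mixture at C11 and N) | CC1=C[C@H]2ON(O[Si](C)(C)C)C(CO[Si](C)(C)C(C)(C)C)[C@H]2[C@H](O[Si](C)(C)C(C)(C)C)[C@@H]1OCc3ccc(OC)cc3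
F4 | step 19 | (Z)-vinyl iodide ketone: 11 with C5H=O replaced by C5H=C4(I)CH3 | C/C(I)=C/[C@H]1ON=C(CO[Si](C)(C)C(C)(C)C)[C@H]1[C@H](O[Si](C)(C)C(C)(C)C)[C@H](OCc2ccc(OC)cc2)C(C)=O
F5 | step 19 | F4 with C10(=O)CH3 replaced by (Z)-C10(CH3)=C1H–C2H2–C3H2–OTBS | C/C(I)=C/[C@H]1ON=C(CO[Si](C)(C)C(C)(C)C)[C@H]1[C@H](O[Si](C)(C)C(C)(C)C)[C@H](OCc2ccc(OC)cc2)/C(C)=C\CCO[Si](C)(C)C(C)(C)C
F6 | step 19 | hydroxy ketone from F5 (C6-OH, C11=O) | C/C(I)=C/[C@@H](O)[C@@H](C(=O)CO[Si](C)(C)C(C)(C)C)[C@H](O[Si](C)(C)C(C)(C)C)[C@H](OCc1ccc(OC)cc1)/C(C)=C\CCO[Si](C)(C)C(C)(C)C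
F7 | step 19 | F6 with C11=C13H2 | C/C(I)=C/[C@@H](O)[C@@H](C(=C)CO[Si](C)(C)C(C)(C)C)[C@H](O[Si](C)(C)C(C)(C)C)[C@H](OCc1ccc(OC)cc1)/C(C)=C\CCO[Si](C)(C)C(C)(C)C
F8 | step 19 | triol (C3-OH, C6-OH, C12-OH) | C/C(I)=C/[C@@H](O)[C@@H](C(=C)CO)[C@H](O[Si](C)(C)C(C)(C)C)[C@H](OCc1ccc(OC)cc1)/C(C)=C\CCO
F9 | step 19 | iodo aldehyde lactone (α-methylene lactone, C3 aldehyde, C4 vinyl iodide) | C/C(I)=C/[C@H]1OC(=O)C(=C)[C@H]1[C@H](O[Si](C)(C)C(C)(C)C)[C@H](OCc2ccc(OC)cc2)/C(C)=C\CC=O
F10 | step 19 | (3S)-3-hydroxy analogue of 27 | C=C1C(=O)O[C@@H]2/C=C(/C)[C@@H](O)C/C=C(/C)[C@@H](OCc3ccc(OC)cc3)[C@@H](O[Si](C)(C)C(C)(C)C)[C@H]12
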